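The vessel is stirred at constant volume and held at one temperature, and the question is what a slow feed does to the side product.

| setting | Monday's | Sunday's | Thursday's | spring | summer | winter | autumn |
|---|---|---|---|---|---|---|---|
| starting material | 49 mM | 49 mM | 49 mM | 49 mM | 49 mM (fed, over 5.0 d) | 49 mM | 49 mM |
| second substrate | 98 mM | 49 mM | 74 mM | 98.0 mM (fed, over 5.0 d) | 98.0 mM | 98.0 mM | 98.0 mM (fed, over 12 h) |
| precatalyst | 4.9 µM | 4.9 µM | 4.9 µM | 4.9 µM | 4.9 µM | 4.9 µM | 4.9 µM |
| remark | run made earlier | run made earlier | run made earlier | all else is in the flask from the start; the feed brings no volume worth counting | all else is in the flask from the start; the feed brings no volume worth counting | everything together at the start | all else is in the flask from the start; the feed brings no volume worth counting |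
| time |  |  |  | 12 d | 12 d | 12 d | 12 d |

| run | time / d | side product / % | target / % | starting material / % |
|---|---|---|---|---|
| Monday's | 1.04 | 23 | 21 | 56 |
| Monday's | 2.08 | 46 | 55 | 1 |
| Monday's | 3.00 | 45 | 56 | 1 |
| Monday's | 4.00 | 49 | 55 | 1 |
| Monday's | 5.00 | 47 | 52 | 0 |
| Monday's | 6.00 | 43 | 54 | 2 |
| Monday's | 8.00 | 47 | 52 | 1 |
| Sunday's | 1.25 | 37 | 56 | 10 |
| Sunday's | 3.00 | 36 | 62 | 1 |
| Sunday's | 4.00 | 37 | 62 | 0 |
| Sunday's | 6.00 | 36 | 63 | 0 |
| Sunday's | 8.00 | 39 | 64 | 0 |
| Sunday's | 10.0 | 39 | 65 | 3 |
| Thursday's | 0.833 | 12 | 20 | 62 |
| Thursday's | 1.25 | 35 | 38 | 27 |
| Thursday's | 1.67 | 42 | 56 | 1 |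
| Thursday's | 2.50 | 41 | 59 | 4 |
| Thursday's | 4.00 | 42 | 59 | 0 |
| Thursday's | 6.00 | 43 | 57 | 1 |
| Thursday's | 10.0 | 40 | 57 | 1 |

(standard deviation of a reading: 1.5 percentage points)

* the flask with the highest amount of side product, in percent of the starting material charged ("all alike" if they lie within 1.5 percentage points) (spring / summer / winter / autumn / all alike)
* final side product, as a percentage of the starting material charged, in spring
* final side product, as a percentage of the starting material charged, in summer
* final side product, as a percentage of the starting material charged, in winter
* final side product, as a percentage of the starting material charged, in autumn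

- a species is counted by the starting material in it: one side product counts as two
- what was read earlier has a scatter of 1.5 percentage points, one standard deviation
- a reading or a percentage of target counts all its forms, free or not

Take the runs in slow motion. In the first stretch Thursday's run still holds 62% of its starting material at 0.833 d. In the middle, side product climbs beside target: Monday's run at 1.04 d reads starting material 56%, target 21%, side product 23%. At the end Monday's run reads starting material 1% at 2.08 d, and side product reads 46% there and 47% at 8.00 d, so I watch how long starting material stands beside target.

That time grows with the second substrate. My own reckoning takes the moment starting material reads 10%: 1.25 d in Sunday's run, and by interpolation 1.52 d in Thursday's and 1.91 d in Monday's. It looks as if starting material waits in a queue behind second substrate. The clearing rate, the charges of second substrate (counted in charges of starting material) that the catalyst clears per day, a zero-order rate, reads 1.52 /d, after a lag of 0.590 d. Thursday's run, not used for the rate, is predicted at 1.59 d, against 1.52 d read.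

For the new flasks the queue time of the full charge, which is Monday's moment read back, is 1.91 d. Spring's feed of 0.400 /d is slower than the clearing rate, so I expect no queue there. Autumn's feed of 4.00 /d ends well before the queue time, so I put autumn beside winter. Summer has fed 38.2% of its starting material at the queue time, and the rest arrives after it, so I put summer lowest and spring between.

The forecast gave 35% for spring, 16% for summer, 46% for winter and 45% for autumn, with winter highest, and held for summer that “side product is strongly suppressed”.

The flasks give 28.7% in spring, 8.60% in summer, 45.2% in winter and 47.8% in autumn, so autumn stands highest, 2.6 percentage points above winter.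

    starting material + target → side product (k = 3.79 × 10⁻⁴ /M/s)
    starting material + enzyme ⇌ complex A (K = 28.0 /M, k = 256 /M/s)
    complex B → enzyme + second product (k = 0.274 /s)
    second substrate + enzyme ⇌ complex B (K = 320 /M, k = 613 /M/s)
    precatalyst → enzyme (k = 9.67 × 10⁻⁶ /s)
    crystals ⇌ target, rate k6*(cs6 - [target]) while solid is left; crystals form when [target] > cs6 (solubility = 26.0 mM, k = 0.00283 /s)
    complex A → enzyme + target (k = 3.38 /s)

Summer's feed of starting material runs 5.0 d, longer than the reckoned queue time of 1.91 d, and summer ends at 8.60% side product, while winter, with its whole charge in from the start, ends at 45.2%. For autumn's neighbour with 240 mM of second substrate, the clearing rate of 1.52 /d reckons a queue time of 3.82 d, twice the 1.91 d of the full charge, and that neighbour ends at 59.6% side product.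

(The data come from a simulation for an exercise; scatter was added.)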